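**Remark:** flavan numbering (O1, C2, C3, C4, C4a, C5–C8, C8a) is used for the target and for the precursor atoms that become these positions.

## Strategy

The route rests on cutting the pyran ring at C4–C4a, the bond from the benzylic CH2 to the A-ring carbon that lies between O1 and the galloylated O5. The key step is a 6-endo intramolecular Friedel–Crafts epoxide–arene cyclisation: in one operation it closes the heterocycle, forms C4–C4a and releases the cis C3 hydroxyl, with C2 and C3 already fixed in the open chain. It exploits that C4a is para to the ether oxygen on C7, whereas the competing C8 is para only to the acylated O5. The precursor is the threo 3-benzyloxy-5-galloyloxyphenyl ether of a 1-aryl-2,3-epoxypropan-1-ol, made by Sharpless kinetic resolution and Mitsunobu inversion.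

Key step: step 6

## Route

Step 1
Reactants: 1 phloroglucinol (threefold excess)
Product: 2 5-(benzyloxy)benzene-1,3-diol
Conditions: BnBr (0.33 equiv), K2CO3 (0.4 equiv), DMF, 0 °C → rt
Reagents that add atoms: benzyl bromide, BrCc1ccccc1
Why: Williamson ether synthesis; with the triol in excess the bromide should be consumed mainly by mono-O-alkylation of one of three equivalent hydroxyls, and the symmetric mono-ether is separated from di-ether and C-benzylated material.

Step 2
Reactants: 3 3,4-bis(benzyloxy)benzaldehyde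
Product: 4 rac-1-[3,4-bis(benzyloxy)phenyl]prop-2-en-1-ol
Conditions: CH2=CHMgBr (1.2 equiv), THF, −20 → 0 °C; then sat. aq. NH4Cl
Reagents that add atoms: vinylmagnesium bromide, C=C[Mg]Br
Why: Grignard 1,2-addition to the aldehyde gives the racemic secondary allylic alcohol; no stereocontrol is needed because the next step resolves it.

Step 3
Reactants: 4 rac-1-[3,4-bis(benzyloxy)phenyl]prop-2-en-1-ol
Product: 5 (S)-[3,4-bis(benzyloxy)phenyl][(2R)-oxiran-2-yl]methanol (erythro)
Conditions: Ti(OiPr)4 (15 mol %), L-(+)-DIPT (20 mol %), t-BuOOH (0.55 equiv), 4 Å MS, CH2Cl2, −20 °C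
Reagents that add atoms: tert-butyl hydroperoxide, CC(C)(C)OO
Why: Sharpless kinetic resolution (Katsuki–Sharpless epoxidation of a secondary allylic alcohol): with L-(+)-DIPT the (R)-enantiomer of 4 should be epoxidised fast and erythro-selectively, which sets the epoxide carbon as R under reagent control while the carbinol carbon keeps its geometry (descriptor S in the product through the change in CIP priorities), and the slow (S)-enantiomer of 4 is left behind and separated.

Step 4
Reactants: 5 (S)-[3,4-bis(benzyloxy)phenyl][(2R)-oxiran-2-yl]methanol; 2 5-(benzyloxy)benzene-1,3-diol (3 equiv)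
Product: 6 3-(benzyloxy)-5-{(R)-[3,4-bis(benzyloxy)phenyl][(2R)-oxiran-2-yl]methoxy}phenol (threo)
Conditions: PPh3 (1.5 equiv), DIAD (1.5 equiv), THF, 0 °C → rt
Reagents that add atoms: none
Why: Mitsunobu etherification: the phenol displaces the oxyphosphonium by SN2 with inversion at the benzylic carbinol (S to R), which turns the erythro epoxy alcohol into the threo ether required for a 2,3-cis flavan, while the epoxide carbon is untouched and the excess of the symmetric diol holds the reaction at the mono-ether.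

Step 5
Reactants: 6 3-(benzyloxy)-5-{(R)-[3,4-bis(benzyloxy)phenyl][(2R)-oxiran-2-yl]methoxy}phenol; 7 3,4,5-tris(benzyloxy)benzoic acid (1.2 equiv)
Product: 8 3-(benzyloxy)-5-{(R)-[3,4-bis(benzyloxy)phenyl][(2R)-oxiran-2-yl]methoxy}phenyl 3,4,5-tris(benzyloxy)benzoate
Conditions: EDC·HCl (1.5 equiv), DMAP (0.2 equiv), CH2Cl2, rt
Reagents that add atoms: none
Why: Steglich esterification of the remaining phenol installs the protected 5-O-galloyl group and at the same time turns this oxygen into the weak donor on which the regiochemistry of step 6 relies.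

Step 6
Reactants: 8 3-(benzyloxy)-5-{(R)-[3,4-bis(benzyloxy)phenyl][(2R)-oxiran-2-yl]methoxy}phenyl 3,4,5-tris(benzyloxy)benzoate
Product: 9 (2R,3R)-7-(benzyloxy)-2-[3,4-bis(benzyloxy)phenyl]-3-hydroxy-3,4-dihydro-2H-chromen-5-yl 3,4,5-tris(benzyloxy)benzoate
Conditions: AuCl3 (5 mol %), AgOTf (15 mol %), 4 Å MS, ClCH2CH2Cl (0.02 M), 0 °C → rt
Reagents that add atoms: none
Why: The cationic gold(III) Lewis acid coordinates the epoxide oxygen, the A-ring carbon between the ether and the ester oxygens attacks the unsubstituted epoxide CH2 from the backside (SN2-like Friedel–Crafts alkylation), and loss of a proton from the arenium ion restores the arene and frees the C3 hydroxyl. The closest known reaction type is the Lewis-acid- or gold-catalysed intramolecular Friedel–Crafts epoxy–arene cyclisation of aryl glycidyl ethers to chroman-3-ols. The pyran ring closes in the 6-endo-tet mode with respect to the epoxide, which should be preferred over 5-exo attack because the internal epoxide carbon is secondary, flanked by the fully substituted C2 and deactivated by the adjacent C–O bond. No stereocentre is created: neither the C2–O nor the C3–O bond is broken, so the threo (R,R) precursor is carried over as the 2,3-cis (2R,3R) flavan. The step needs regioselectivity between the two carbons ortho to the tethering oxygen, and the substrate is designed to secure it electronically: the carbon that becomes C4a is para to the benzyl ether oxygen, a strong donor, whereas the carbon that would become C8 is para only to the ester oxygen, whose lone pair is tied up by the carbonyl group, so the arenium ion of the wanted closure should be the better stabilised one. Attack of the B ring on the same CH2 would need a 5-endo closure from a less activated catechol diether and is not expected to compete.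

Step 7
Reactants: 9 (2R,3R)-7-(benzyloxy)-2-[3,4-bis(benzyloxy)phenyl]-3-hydroxy-3,4-dihydro-2H-chromen-5-yl 3,4,5-tris(benzyloxy)benzoate; 7 3,4,5-tris(benzyloxy)benzoic acid (2 equiv)
Product: 10 (2R,3R)-7-(benzyloxy)-2-[3,4-bis(benzyloxy)phenyl]-3,4-dihydro-2H-chromene-3,5-diyl bis[3,4,5-tris(benzyloxy)benzoate]
Conditions: EDC·HCl (2.5 equiv), DMAP (0.5 equiv), CH2Cl2, rt
Reagents that add atoms: none
Why: Steglich esterification of the axial secondary C3 hydroxyl touches no stereocentre, and an acyl shift between O5 and O3 would be harmless because both oxygens carry the same acyl group in the product.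

Step 8
Reactants: 10 (2R,3R)-7-(benzyloxy)-2-[3,4-bis(benzyloxy)phenyl]-3,4-dihydro-2H-chromene-3,5-diyl bis[3,4,5-tris(benzyloxy)benzoate]
Product: 11 (−)-epicatechin 3,5-di-O-gallate
Conditions: H2 (1 atm), 20% Pd(OH)2/C, THF–MeOH (1:1), rt
Reagents that add atoms: none
Why: Catalytic hydrogenolysis should cleave all nine benzyl ethers under neutral conditions that leave both gallate esters and the C2 and C3 stereocentres untouched.

## Compound list

1 | phloroglucinol | Oc1cc(O)cc(O)c1 | starting material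
2 | 5-(benzyloxy)benzene-1,3-diol | Oc1cc(O)cc(OCc2ccccc2)c1 | intermediate
3 | 3,4-bis(benzyloxy)benzaldehyde | O=Cc1ccc(OCc2ccccc2)c(OCc2ccccc2)c1 | starting material
4 | rac-1-[3,4-bis(benzyloxy)phenyl]prop-2-en-1-ol | C=CC(O)c1ccc(OCc2ccccc2)c(OCc2ccccc2)c1 | intermediate
5 | (S)-[3,4-bis(benzyloxy)phenyl][(2R)-oxiran-2-yl]methanol | O[C@@H](c1ccc(OCc2ccccc2)c(OCc2ccccc2)c1)[C@H]1CO1 | intermediate
6 | 3-(benzyloxy)-5-{(R)-[3,4-bis(benzyloxy)phenyl][(2R)-oxiran-2-yl]methoxy}phenol | Oc1cc(OCc2ccccc2)cc(O[C@H](c2ccc(OCc3ccccc3)c(OCc3ccccc3)c2)[C@H]2CO2)c1 | intermediate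
7 | 3,4,5-tris(benzyloxy)benzoic acid | OC(=O)c1cc(OCc2ccccc2)c(OCc2ccccc2)c(OCc2ccccc2)c1 | starting material
8 | 3-(benzyloxy)-5-{(R)-[3,4-bis(benzyloxy)phenyl][(2R)-oxiran-2-yl]methoxy}phenyl 3,4,5-tris(benzyloxy)benzoate | O=C(Oc1cc(OCc2ccccc2)cc(O[C@H](c2ccc(OCc3ccccc3)c(OCc3ccccc3)c2)[C@H]2CO2)c1)c1cc(OCc2ccccc2)c(OCc2ccccc2)c(OCc2ccccc2)c1 | intermediate
9 | (2R,3R)-7-(benzyloxy)-2-[3,4-bis(benzyloxy)phenyl]-3-hydroxy-3,4-dihydro-2H-chromen-5-yl 3,4,5-tris(benzyloxy)benzoate | O=C(Oc1cc(OCc2ccccc2)cc2c1C[C@@H](O)[C@@H](c1ccc(OCc3ccccc3)c(OCc3ccccc3)c1)O2)c1cc(OCc2ccccc2)c(OCc2ccccc2)c(OCc2ccccc2)c1 | intermediate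
10 | (2R,3R)-7-(benzyloxy)-2-[3,4-bis(benzyloxy)phenyl]-3,4-dihydro-2H-chromene-3,5-diyl bis[3,4,5-tris(benzyloxy)benzoate] | O=C(Oc1cc(OCc2ccccc2)cc2c1C[C@@H](OC(=O)c1cc(OCc3ccccc3)c(OCc3ccccc3)c(OCc3ccccc3)c1)[C@@H](c1ccc(OCc3ccccc3)c(OCc3ccccc3)c1)O2)c1cc(OCc2ccccc2)c(OCc2ccccc2)c(OCc2ccccc2)c1 | intermediate
11 | (−)-epicatechin 3,5-di-O-gallate | O=C(Oc1cc(O)cc2c1C[C@@H](OC(=O)c1cc(O)c(O)c(O)c1)[C@@H](c1ccc(O)c(O)c1)O2)c1cc(O)c(O)c(O)c1 | target

## Step count

Total steps: 8. Longest linear sequence: 7 (steps 2–8, from aldehyde 3).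

## Steps most likely to fail

**Step 6 (key cyclisation).** The ring may close at the other carbon ortho to the ether oxygen (the one between the ether and the benzyl ether oxygens), because the electronic bias of the ester is modest. The Lewis acid may also ionise the electron-rich benzylic C2–O bond before the epoxide is opened.

Fallback: it sets out from epoxy alcohol 5 and phloroglucinol 1 and comes back to the route at target 11.
- Mitsunobu etherification of 5 with a fivefold excess of 1 should give 5-{(R)-[3,4-bis(benzyloxy)phenyl][(2R)-oxiran-2-yl]methoxy}benzene-1,3-diol F1.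
- In F1 the two carbons ortho to the ether oxygen are equivalent and the ring is far more nucleophilic. Cyclisation in hexafluoroisopropanol at room temperature therefore has no regiochemical choice and should give (2R,3R)-2-[3,4-bis(benzyloxy)phenyl]chromane-3,5,7-triol F2.
- The unhindered 7-hydroxyl would be silylated with TBDPSCl/imidazole at low temperature in preference to the 5-hydroxyl (flanked by C4a and its CH2) and the secondary alcohol. This should give (2R,3R)-2-[3,4-bis(benzyloxy)phenyl]-7-[(tert-butyldiphenylsilyl)oxy]chromane-3,5-diol F3.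
- Double Steglich esterification with acid 7 would give (2R,3R)-2-[3,4-bis(benzyloxy)phenyl]-7-[(tert-butyldiphenylsilyl)oxy]-3,4-dihydro-2H-chromene-3,5-diyl bis[3,4,5-tris(benzyloxy)benzoate] F4.
- HF·pyridine in THF would remove the silyl group to give (2R,3R)-2-[3,4-bis(benzyloxy)phenyl]-7-hydroxy-3,4-dihydro-2H-chromene-3,5-diyl bis[3,4,5-tris(benzyloxy)benzoate] F5.
- Hydrogenolysis over Pd(OH)2/C then gives 11.

**Step 4 (Mitsunobu).** The oxyphosphonium of the electron-rich, hindered benzylic carbinol may ionise, so that inversion is incomplete and the erythro diastereomer forms alongside the threo ether. Conversion may also stall. Enantiopurity is not at stake, since the epoxide stereocentre turns any scrambling into separable diastereomers.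

Fallback: it sets out from aldehyde 3 and diol 2 and comes back at ether 6, forming the aryl ether bond by SN2 opening of a cis-epoxide instead.
- Z-selective Still–Gennari olefination of 3 should give methyl (Z)-3-[3,4-bis(benzyloxy)phenyl]prop-2-enoate F6.
- DIBAL-H reduction gives (Z)-3-[3,4-bis(benzyloxy)phenyl]prop-2-en-1-ol F7.
- Sharpless epoxidation with D-(−)-DIPT gives [(2R,3S)-3-[3,4-bis(benzyloxy)phenyl]oxiran-2-yl]methanol F8.
- The phenoxide of 2 (excess, aqueous NaOH, 70 °C) should open F8 at the benzylic carbon with inversion to give (2R,3R)-3-[3-(benzyloxy)-5-hydroxyphenoxy]-3-[3,4-bis(benzyloxy)phenyl]propane-1,2-diol F9, which already has the threo arrangement.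
- Dehydrative closure of the 1,2-diol through its primary hydroxyl (PPh3/DIAD, via the cyclic dioxaphosphorane, retention at the secondary carbon) gives 6.

**Step 3 (kinetic resolution).** Epoxidation of the monosubstituted alkene is slow, and the two enantiomers of 4 may not be discriminated well enough. Epoxy alcohol 5 of high enantiomeric purity would then be available only at low conversion.

Fallback: it sets out from racemic 4 and comes back at 5, separating the resolution from the epoxidation.
- Lipase-catalysed acylation (Candida antarctica lipase B, vinyl acetate, MTBE) should acylate the (R)-enantiomer selectively to give (R)-1-[3,4-bis(benzyloxy)phenyl]prop-2-en-1-yl acetate F10, which is separated from unreacted (S)-alcohol.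
- Methanolysis (K2CO3, MeOH) gives (R)-1-[3,4-bis(benzyloxy)phenyl]prop-2-en-1-ol F11.
- Sharpless epoxidation of F11 with L-(+)-DIPT, now the matched pair and run to full conversion, gives 5.

## Further compounds

F1 | step 6 | 5-{(R)-[3,4-bis(benzyloxy)phenyl][(2R)-oxiran-2-yl]methoxy}benzene-1,3-diol | Oc1cc(O)cc(O[C@H](c2ccc(OCc3ccccc3)c(OCc3ccccc3)c2)[C@H]2CO2)c1
F2 | step 6 | (2R,3R)-2-[3,4-bis(benzyloxy)phenyl]chromane-3,5,7-triol | Oc1cc(O)cc2c1C[C@@H](O)[C@@H](c1ccc(OCc3ccccc3)c(OCc3ccccc3)c1)O2
F3 | step 6 | (2R,3R)-2-[3,4-bis(benzyloxy)phenyl]-7-[(tert-butyldiphenylsilyl)oxy]chromane-3,5-diol | Oc1cc(O[Si](c2ccccc2)(c2ccccc2)C(C)(C)C)cc2c1C[C@@H](O)[C@@H](c1ccc(OCc3ccccc3)c(OCc3ccccc3)c1)O2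
F4 | step 6 | (2R,3R)-2-[3,4-bis(benzyloxy)phenyl]-7-[(tert-butyldiphenylsilyl)oxy]-3,4-dihydro-2H-chromene-3,5-diyl bis[3,4,5-tris(benzyloxy)benzoate] | O=C(Oc1cc(O[Si](c2ccccc2)(c2ccccc2)C(C)(C)C)cc2c1C[C@@H](OC(=O)c1cc(OCc3ccccc3)c(OCc3ccccc3)c(OCc3ccccc3)c1)[C@@H](c1ccc(OCc3ccccc3)c(OCc3ccccc3)c1)O2)c1cc(OCc2ccccc2)c(OCc2ccccc2)c(OCc2ccccc2)c1
F5 | step 6 | (2R,3R)-2-[3,4-bis(benzyloxy)phenyl]-7-hydroxy-3,4-dihydro-2H-chromene-3,5-diyl bis[3,4,5-tris(benzyloxy)benzoate] | O=C(Oc1cc(O)cc2c1C[C@@H](OC(=O)c1cc(OCc3ccccc3)c(OCc3ccccc3)c(OCc3ccccc3)c1)[C@@H](c1ccc(OCc3ccccc3)c(OCc3ccccc3)c1)O2)c1cc(OCc2ccccc2)c(OCc2ccccc2)c(OCc2ccccc2)c1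
F6 | step 4 | methyl (Z)-3-[3,4-bis(benzyloxy)phenyl]prop-2-enoate | COC(=O)/C=C\c1ccc(OCc2ccccc2)c(OCc2ccccc2)c1
F7 | step 4 | (Z)-3-[3,4-bis(benzyloxy)phenyl]prop-2-en-1-ol | OC/C=C\c1ccc(OCc2ccccc2)c(OCc2ccccc2)c1
F8 | step 4 | [(2R,3S)-3-[3,4-bis(benzyloxy)phenyl]oxiran-2-yl]methanol | OC[C@H]1O[C@H]1c1ccc(OCc2ccccc2)c(OCc2ccccc2)c1
F9 | step 4 | (2R,3R)-3-[3-(benzyloxy)-5-hydroxyphenoxy]-3-[3,4-bis(benzyloxy)phenyl]propane-1,2-diol | OC[C@@H](O)[C@H](Oc1cc(O)cc(OCc2ccccc2)c1)c1ccc(OCc2ccccc2)c(OCc2ccccc2)c1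
F10 | step 3 | (R)-1-[3,4-bis(benzyloxy)phenyl]prop-2-en-1-yl acetate | C=C[C@@H](OC(C)=O)c1ccc(OCc2ccccc2)c(OCc2ccccc2)c1
F11 | step 3 | (R)-1-[3,4-bis(benzyloxy)phenyl]prop-2-en-1-ol | C=C[C@@H](O)c1ccc(OCc2ccccc2)c(OCc2ccccc2)c1
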